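**Retrosynthetic overview**
1. Ring A (carbocycle C4a–C8a) is closed last, at C4a=C5(Cl): a cathodically generated chlorozinc enolate of a dichloromethyl ketone adds to the γ-pyranone carbonyl; dehydration and desilylation follow in the work-up.
2. The dichloromethyl ketone (C5–C6) comes from (dichloromethyl)lithium opening of a dioxolanone; the C7–C8 bond comes from the aldol of the L-lactic acid/pivaldehyde dioxolanone enolate with a 4-oxopyran-3-carbaldehyde, which sets C7 and C8.
3. The pyranone aldehyde comes from chlorokojic acid: Arbuzov, Horner–Wadsworth–Emmons with the side-chain enal (C1'=C2'), then OH → OTf → CHO.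
4. The side-chain enal comes from (S)-α-methyl-γ-butyrolactone (C5' bought): lactol, Wittig (C3'=C4'), silylation.
5. Ring order: pyran ring B is bought in chlorokojic acid; ring A is formed in the final step.

Assumption: the four starting materials are taken as commercial single compounds; isochromenone numbering of the target (C1–C8a, side chain C1'–C7') is used for all intermediates.
Abbreviation: SC = (1E,3E,5S)-3,5-dimethyl-7-(triethylsilyloxy)hepta-1,3-dien-1-yl.

**Route**

Step 1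
Reactants: 1 (S)-α-methyl-γ-butyrolactone [(3S)-3-methyloxolan-2-one]
Product: 2 (3S)-3-methyloxolan-2-ol (lactol; anomer mixture)
Conditions: i-Bu2AlH (1.05 equiv), CH2Cl2, −78 °C; aq. potassium sodium tartrate (KNaC4H4O6)
Reagents that add atoms: none
Why: Lactone-to-lactol half-reduction stops at the aluminium hemiacetal at −78 °C, and the non-basic conditions leave the bought C3 stereocentre untouched.

Step 2
Reactants: 2 (3S)-3-methyloxolan-2-ol; 3 2-(triphenyl-λ5-phosphanylidene)propanal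
Product: 4 (2E,4S)-6-hydroxy-2,4-dimethylhex-2-enal
Conditions: toluene, 90 °C, 16 h
Reagents that add atoms: none
Why: Wittig olefination of the open hydroxy-aldehyde form with a formyl-stabilised ylide gives the (E)-2-methyl enal (C3'=C4'), and the neutral ylide is too weak a base to epimerise the α-stereocentre.

Step 3
Reactants: 4 (2E,4S)-6-hydroxy-2,4-dimethylhex-2-enal
Product: 5 (2E,4S)-2,4-dimethyl-6-(triethylsilyloxy)hex-2-enal
Conditions: Et3SiCl, imidazole, CH2Cl2, 0 °C
Reagents that add atoms: chlorotriethylsilane, CC[Si](Cl)(CC)CC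
Why: Standard O-silylation masks the primary hydroxyl against the later enolate and carbenoid steps and is labile enough to be removed in the final acidic work-up.

Step 4
Reactants: 6 chlorokojic acid [2-(chloromethyl)-5-hydroxy-4H-pyran-4-one]
Product: 7 diethyl [(5-hydroxy-4-oxo-4H-pyran-2-yl)methyl]phosphonate
Conditions: P(OEt)3 (3 equiv, neat), 120 °C
Reagents that add atoms: triethyl phosphite, CCOP(OCC)OCC
Why: Michaelis–Arbuzov reaction of the activated allylic-type chloride is driven by loss of volatile chloroethane.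

Step 5
Reactants: 7 diethyl [(5-hydroxy-4-oxo-4H-pyran-2-yl)methyl]phosphonate; 5 (2E,4S)-2,4-dimethyl-6-(triethylsilyloxy)hex-2-enal
Product: 9 5-hydroxy-2-SC-4H-pyran-4-one, via dilithio phosphonate 8 (not isolated)
Conditions: LiN(SiMe3)2 (2.1 equiv), THF, −78 °C; then 5, −78 → 0 °C; AcOH
Reagents that add atoms: none
Why: Horner–Wadsworth–Emmons olefination of the conjugated phosphonate carbanion forms C1'=C2' with E geometry, and carbonyl addition at −78 °C outruns γ-deprotonation of 5, so C5' is not epimerised.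

Step 6
Reactants: 9 5-hydroxy-2-SC-4H-pyran-4-one
Product: 10 4-oxo-6-SC-4H-pyran-3-yl trifluoromethanesulfonate
Conditions: PhNTf2, Et3N, DMAP (cat.), CH2Cl2, 0 °C → rt
Reagents that add atoms: N-phenylbis(trifluoromethanesulfonimide), O=S(=O)(N(c1ccccc1)S(=O)(=O)C(F)(F)F)C(F)(F)F
Why: O-triflation of the acidic enolic hydroxyl, the only free OH, gives an enol triflate ready for oxidative addition.

Step 7
Reactants: 10 4-oxo-6-SC-4H-pyran-3-yl trifluoromethanesulfonate
Product: 11 4-oxo-6-SC-4H-pyran-3-carbaldehyde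
Conditions: Pd(OAc)2 (5 mol %), dppp (5 mol %), CO (1 atm), Et3SiH, Et3N, DMF, 70 °C
Reagents that add atoms: carbon monoxide, [C-]#[O+]
Why: Palladium-catalysed reductive carbonylation (oxidative addition of the triflate to zerovalent palladium, CO insertion, Si–H hydride transfer to the acyl-palladium) installs the C8 aldehyde carbon directly.

Step 8
Reactants: 12 L-lactic acid [(S)-2-hydroxypropanoic acid]
Product: 13 (2S,5S)-2-tert-butyl-5-methyl-1,3-dioxolan-4-one
Conditions: t-BuCHO, TsOH (cat.), H2SO4 (cat.), pentane, reflux, Dean–Stark; recrystallisation (Et2O–pentane, −78 °C)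
Reagents that add atoms: pivaldehyde (2,2-dimethylpropanal), CC(C)(C)C=O
Why: Acid-catalysed acetalisation (Seebach self-regeneration of stereocentres) gives mainly the cis acetal, whose new C2 centre is fixed by the bought lactate centre; crystallisation removes the trans isomer.

Step 9
Reactants: 13 (2S,5S)-2-tert-butyl-5-methyl-1,3-dioxolan-4-one; 11 4-oxo-6-SC-4H-pyran-3-carbaldehyde
Product: 16 (2S,5R)-2-tert-butyl-5-methyl-5-[(R)-(4-oxo-6-SC-4H-pyran-3-yl)(trimethylsilyloxy)methyl]-1,3-dioxolan-4-one, via lithium enolate 14 (not isolated), via lithium aldolate 15 (not isolated)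
Conditions: LiN(i-Pr)2, THF, −78 °C; then 11, −78 °C, 30 min; then Me3SiCl, −78 → −40 °C
Reagents that add atoms: chlorotrimethylsilane, C[Si](C)(C)Cl
Why: In this lithium-enolate aldol addition the acetal tert-butyl group (set by the lactate centre) makes the aldehyde add anti to it, giving C7 as R, and a chair Zimmerman–Traxler transition state of the ring-locked enolate (methyl cis to O–Li, aldehyde substituent equatorial) places C7–CH3 and C8–O syn, giving C8 as R, while in situ silylation blocks retro-aldol.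

Step 10
Reactants: 16 (2S,5R)-2-tert-butyl-5-methyl-5-[(R)-(4-oxo-6-SC-4H-pyran-3-yl)(trimethylsilyloxy)methyl]-1,3-dioxolan-4-one
Product: 18 3-[(1R,2R)-4,4-dichloro-2-hydroxy-2-methyl-3-oxo-1-(trimethylsilyloxy)butyl]-6-SC-4H-pyran-4-one, via lithium hemiketal alkoxide 17 (not isolated)
Conditions: CH2Cl2 (3 equiv), n-BuLi (2.5 equiv), THF, −100 °C; then 16, −100 °C; AcOH, −100 °C → rt
Reagents that add atoms: dichloromethane (used as (dichloromethyl)lithium, [Li]C(Cl)Cl), ClCCl
Why: In this Köbrich carbenoid acylation, (dichloromethyl)lithium adds to the activated dioxolanone carbonyl (far more electrophilic than the vinylogous-ester pyranone carbonyl) to give a tetrahedral alkoxide that is stable at −100 °C and on protonation collapses with loss of pivaldehyde to the dichloromethyl ketone, leaving C7 and C8 untouched.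

Step 11
Reactants: 18 3-[(1R,2R)-4,4-dichloro-2-hydroxy-2-methyl-3-oxo-1-(trimethylsilyloxy)butyl]-6-SC-4H-pyran-4-one
Product: 22 (7R,8R)-5-chloro-7,8-dihydroxy-3-[(1E,3E,5S)-7-hydroxy-3,5-dimethylhepta-1,3-dien-1-yl]-7-methyl-7,8-dihydro-6H-isochromen-6-one (CNP0531745.1), via chlorozinc enolate 19 (not isolated), via chlorozinc aldolate 20 (not isolated), via disilyl ether of the target 21 (not isolated)
Conditions: undivided cell, Zn anode, glassy-carbon cathode, Et4NCl (0.1 M), DMF, 0 °C, −1.25 V vs SCE, 2.1 F/mol, 18 added over 4 h; then AcOH–THF–H2O (3:1:1), rt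
Reagents that add atoms: none
Why: Proposed new method: two-electron cathodic cleavage of one C–Cl bond of the gem-dichloromethyl ketone (expected near −1.2 V vs SCE, about 0.5 V positive of the dienyl-pyranone; direct or via freshly electrodeposited zinc) in the presence of divalent zinc ions from the sacrificial anode gives a chlorozinc α-chloro enolate, which the tertiary C7–OH (about ten pK units too weak an acid) does not quench and which, through a closed zinc-bridged transition state that binds the pyranone oxygen, adds 1,2 to the pyranone carbonyl (6-exo, favoured over conjugate attack at C1) to close ring A; acetic acid then ionises the 4-pyranol to a pyrylium ion that loses the acidic C5 proton to give the chloro-pyranylidene ketone while the silyl ethers hydrolyse; the closest known reaction types are the sacrificial-anode electrochemical Reformatsky reaction, the chromium dichloride-mediated condensation of dichloromethyl ketones with aldehydes to α-chloro enones and Reformatsky additions to 4-pyranones that give ylidene acetates, none of which has been used as an electroreductive ring closure onto a γ-pyranone; no stereocentre is formed or touched.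

**Compound list**
1 | (S)-α-methyl-γ-butyrolactone [(3S)-3-methyloxolan-2-one] | C[C@H]1CCOC1=O | starting material
2 | (3S)-3-methyloxolan-2-ol | C[C@H]1CCOC1O | intermediate
3 | 2-(triphenyl-λ5-phosphanylidene)propanal | CC(C=O)=P(c1ccccc1)(c1ccccc1)c1ccccc1 | starting material
4 | (2E,4S)-6-hydroxy-2,4-dimethylhex-2-enal | O=C/C(C)=C/[C@@H](C)CCO | intermediate
5 | (2E,4S)-2,4-dimethyl-6-(triethylsilyloxy)hex-2-enal | O=C/C(C)=C/[C@@H](C)CCO[Si](CC)(CC)CC | intermediate
6 | chlorokojic acid [2-(chloromethyl)-5-hydroxy-4H-pyran-4-one] | O=C1C=C(CCl)OC=C1O | starting material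
7 | diethyl [(5-hydroxy-4-oxo-4H-pyran-2-yl)methyl]phosphonate | CCOP(=O)(CC1=CC(=O)C(O)=CO1)OCC | intermediate
8 | dilithio derivative of 7 (lithium pyranolate, α-lithio phosphonate) | CCOP(=O)(C([Li])C1=CC(=O)C(O[Li])=CO1)OCC | intermediate
9 | 2-[(1E,3E,5S)-3,5-dimethyl-7-(triethylsilyloxy)hepta-1,3-dien-1-yl]-5-hydroxy-4H-pyran-4-one | O=C1C=C(/C=C/C(C)=C/[C@@H](C)CCO[Si](CC)(CC)CC)OC=C1O | intermediate
10 | 6-[(1E,3E,5S)-3,5-dimethyl-7-(triethylsilyloxy)hepta-1,3-dien-1-yl]-4-oxo-4H-pyran-3-yl trifluoromethanesulfonate | O=C1C=C(/C=C/C(C)=C/[C@@H](C)CCO[Si](CC)(CC)CC)OC=C1OS(=O)(=O)C(F)(F)F | intermediate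
11 | 6-[(1E,3E,5S)-3,5-dimethyl-7-(triethylsilyloxy)hepta-1,3-dien-1-yl]-4-oxo-4H-pyran-3-carbaldehyde | O=CC1=COC(/C=C/C(C)=C/[C@@H](C)CCO[Si](CC)(CC)CC)=CC1=O | intermediate
12 | L-lactic acid [(S)-2-hydroxypropanoic acid] | C[C@H](O)C(=O)O | starting material
13 | (2S,5S)-2-tert-butyl-5-methyl-1,3-dioxolan-4-one | C[C@@H]1O[C@H](C(C)(C)C)OC1=O | intermediate
14 | lithium (2S)-2-tert-butyl-5-methyl-1,3-dioxol-4-olate | CC1=C(O[Li])O[C@@H](C(C)(C)C)O1 | intermediate
15 | lithium (R)-[(2S,4R)-2-tert-butyl-4-methyl-5-oxo-1,3-dioxolan-4-yl](4-oxo-6-SC-4H-pyran-3-yl)methanolate | C[C@]1([C@H](O[Li])C2=COC(/C=C/C(C)=C/[C@@H](C)CCO[Si](CC)(CC)CC)=CC2=O)O[C@H](C(C)(C)C)OC1=O | intermediate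
16 | (2S,5R)-2-tert-butyl-5-methyl-5-[(R)-(4-oxo-6-SC-4H-pyran-3-yl)(trimethylsilyloxy)methyl]-1,3-dioxolan-4-one | C[C@]1([C@H](O[Si](C)(C)C)C2=COC(/C=C/C(C)=C/[C@@H](C)CCO[Si](CC)(CC)CC)=CC2=O)O[C@H](C(C)(C)C)OC1=O | intermediate
17 | lithium 4-(dichloromethyl)-1,3-dioxolan-4-olate adduct of 16 (C4 configuration undefined) | C[C@]1([C@H](O[Si](C)(C)C)C2=COC(/C=C/C(C)=C/[C@@H](C)CCO[Si](CC)(CC)CC)=CC2=O)O[C@H](C(C)(C)C)OC1(O[Li])C(Cl)Cl | intermediate
18 | 3-[(1R,2R)-4,4-dichloro-2-hydroxy-2-methyl-3-oxo-1-(trimethylsilyloxy)butyl]-6-SC-4H-pyran-4-one | C[C@@](O)([C@H](O[Si](C)(C)C)C1=COC(/C=C/C(C)=C/[C@@H](C)CCO[Si](CC)(CC)CC)=CC1=O)C(=O)C(Cl)Cl | intermediate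
19 | chlorozinc enolate of 18 (O–ZnCl on C6, one Cl left on C5) | C[C@@](O)([C@H](O[Si](C)(C)C)C1=COC(/C=C/C(C)=C/[C@@H](C)CCO[Si](CC)(CC)CC)=CC1=O)C(O[Zn]Cl)=CCl | intermediate
20 | (7R,8R)-5-chloro-4a-(chlorozinciooxy)-7-hydroxy-7-methyl-3-SC-8-(trimethylsilyloxy)-4a,5,7,8-tetrahydro-6H-isochromen-6-one | CC(/C=C/C1=CC2(O[Zn]Cl)C(Cl)C(=O)[C@](C)(O)[C@H](O[Si](C)(C)C)C2=CO1)=C\[C@@H](C)CCO[Si](CC)(CC)CC | intermediate
21 | (7R,8R)-5-chloro-7-hydroxy-7-methyl-3-SC-8-(trimethylsilyloxy)-7,8-dihydro-6H-isochromen-6-one | CC(/C=C/C1=CC2=C(Cl)C(=O)[C@](C)(O)[C@H](O[Si](C)(C)C)C2=CO1)=C\[C@@H](C)CCO[Si](CC)(CC)CC | intermediate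
22 | (7R,8R)-5-chloro-7,8-dihydroxy-3-[(1E,3E,5S)-7-hydroxy-3,5-dimethylhepta-1,3-dien-1-yl]-7-methyl-7,8-dihydro-6H-isochromen-6-one | CC(/C=C/C1=CC2=C(Cl)C(=O)[C@](C)(O)[C@H](O)C2=CO1)=C\[C@@H](C)CCO | target

**Step count and risks**

Total steps: 11. Longest linear sequence: 9 (steps 1, 2, 3, 5, 6, 7, 9, 10, 11, from 1 to 22).

Three steps most likely to fail:

Step 11 (proposed new electroreductive ring closure). Possible failures: self-protonation of the enolate by unreacted 18 (hence slow addition), over-reduction of the second C–Cl bond or of the product chromophore, conjugate attack at C1, or Darzens closure of the aldolate. Fallback with known chemistry, setting out from 16 and coming back at 22: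
- chloromethyllithium (ICH2Cl, MeLi·LiBr, THF, −78 °C; AcOH) opens the dioxolanone to the chloromethyl ketone F1;
- N-(trimethylsilyl)imidazole caps the C7 hydroxyl to give the bis(trimethylsilyl) ether F2;
- Lawesson's reagent (toluene, 80 °C) converts the pyranone carbonyl into the pyran-4-thione F3, which is S-alkylated in the flask by its own chloromethyl ketone to the sulfur-bridged 4-(alkylthio)pyrylium chloride F4;
- Et3N and PPh3 bring about an Eschenmoser sulfide contraction, in which the sulfur bridge forces C5 onto C4a, giving the deschloro pyranylidene ketone F5;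
- N-chlorosuccinimide (CH2Cl2, 0 °C) chlorinates the nucleophilic C5 to the tris-silyl ether of the target F6;
- AcOH–THF–H2O then gives 22.

Step 9 (aldol). Possible failures: only modest selectivity at C8, competing conjugate addition at the pyranone C2, or retro-aldol before silylation. Fallback, setting out from 15 and coming back at 16:
- the aldolate is quenched with NH4Cl to the C8-epimeric alcohols F7;
- Dess–Martin periodinane oxidises these to the C8 ketone F8;
- Zn(BH4)2 (Et2O, −78 °C) reduces it under 1,3-chelation between the C8 ketone and the lactone carbonyl, with hydride delivered anti to the C7 methyl, to the (R)-alcohol F9;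
- Me3SiCl/imidazole gives 16.
Here C8 is set by substrate-controlled ketone reduction instead of by aldol facial selectivity.

Step 10 (carbenoid acylation). Possible failures: the fragile, bulky carbenoid may add sluggishly to the neopentyl-type carbonyl or attack the pyranone. Fallback, setting out from 16 and coming back at 18:
- MeLi (THF, −78 °C; AcOH) gives the methyl ketone F10;
- detrifluoroacetylative diazo transfer (LiN(SiMe3)2 then CF3CO2CH2CF3; then MsN3, Et3N, aq. MeCN) proceeds through the trifluoroacetyl ketone F11 to the diazoketone F12;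
- PhICl2 with catalytic pyridine (CH2Cl2, 0 °C) converts the diazo carbon into the CHCl2 group, giving 18.

**Further compounds**
F1 | step 11 | 3-[(1R,2R)-4-chloro-2-hydroxy-2-methyl-3-oxo-1-(trimethylsilyloxy)butyl]-6-SC-4H-pyran-4-one | C[C@@](O)([C@H](O[Si](C)(C)C)C1=COC(/C=C/C(C)=C/[C@@H](C)CCO[Si](CC)(CC)CC)=CC1=O)C(=O)CCl
F2 | step 11 | 3-[(1R,2R)-4-chloro-2-methyl-3-oxo-1,2-bis(trimethylsilyloxy)butyl]-6-SC-4H-pyran-4-one | C[C@@](O[Si](C)(C)C)([C@H](O[Si](C)(C)C)C1=COC(/C=C/C(C)=C/[C@@H](C)CCO[Si](CC)(CC)CC)=CC1=O)C(=O)CCl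
F3 | step 11 | 3-[(1R,2R)-4-chloro-2-methyl-3-oxo-1,2-bis(trimethylsilyloxy)butyl]-6-SC-4H-pyran-4-thione | C[C@@](O[Si](C)(C)C)([C@H](O[Si](C)(C)C)C1=COC(/C=C/C(C)=C/[C@@H](C)CCO[Si](CC)(CC)CC)=CC1=S)C(=O)CCl
F4 | step 11 | sulfur-bridged pyrylium chloride (seven-membered ring C4a–S–C5H2–C6(=O)–C7–C8–C8a fused to the pyrylium; 7R,8R; both O-SiMe3) | C[C@@]1(O[Si](C)(C)C)[C@H](O[Si](C)(C)C)c2c[o+]c(/C=C/C(C)=C/[C@@H](C)CCO[Si](CC)(CC)CC)cc2SCC1=O.[Cl-]
F5 | step 11 | (7R,8R)-7-methyl-3-SC-7,8-bis(trimethylsilyloxy)-7,8-dihydro-6H-isochromen-6-one | CC(/C=C/C1=CC2=CC(=O)[C@](C)(O[Si](C)(C)C)[C@H](O[Si](C)(C)C)C2=CO1)=C\[C@@H](C)CCO[Si](CC)(CC)CC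
F6 | step 11 | (7R,8R)-5-chloro-7-methyl-3-SC-7,8-bis(trimethylsilyloxy)-7,8-dihydro-6H-isochromen-6-one | CC(/C=C/C1=CC2=C(Cl)C(=O)[C@](C)(O[Si](C)(C)C)[C@H](O[Si](C)(C)C)C2=CO1)=C\[C@@H](C)CCO[Si](CC)(CC)CC
F7 | step 9 | (2S,5R)-2-tert-butyl-5-[hydroxy(4-oxo-6-SC-4H-pyran-3-yl)methyl]-5-methyl-1,3-dioxolan-4-one (carbinol epimers) | C[C@]1(C(O)C2=COC(/C=C/C(C)=C/[C@@H](C)CCO[Si](CC)(CC)CC)=CC2=O)O[C@H](C(C)(C)C)OC1=O
F8 | step 9 | (2S,5R)-2-tert-butyl-5-methyl-5-[(4-oxo-6-SC-4H-pyran-3-yl)carbonyl]-1,3-dioxolan-4-one | C[C@]1(C(=O)C2=COC(/C=C/C(C)=C/[C@@H](C)CCO[Si](CC)(CC)CC)=CC2=O)O[C@H](C(C)(C)C)OC1=O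
F9 | step 9 | (2S,5R)-2-tert-butyl-5-[(R)-hydroxy(4-oxo-6-SC-4H-pyran-3-yl)methyl]-5-methyl-1,3-dioxolan-4-one | C[C@]1([C@H](O)C2=COC(/C=C/C(C)=C/[C@@H](C)CCO[Si](CC)(CC)CC)=CC2=O)O[C@H](C(C)(C)C)OC1=O
F10 | step 10 | 3-[(1R,2R)-2-hydroxy-2-methyl-3-oxo-1-(trimethylsilyloxy)butyl]-6-SC-4H-pyran-4-one | C[C@@](O)([C@H](O[Si](C)(C)C)C1=COC(/C=C/C(C)=C/[C@@H](C)CCO[Si](CC)(CC)CC)=CC1=O)C(C)=O
F11 | step 10 | 3-[(1R,2R)-6,6,6-trifluoro-2-hydroxy-2-methyl-3,5-dioxo-1-(trimethylsilyloxy)hexyl]-6-SC-4H-pyran-4-one | C[C@@](O)([C@H](O[Si](C)(C)C)C1=COC(/C=C/C(C)=C/[C@@H](C)CCO[Si](CC)(CC)CC)=CC1=O)C(=O)CC(=O)C(F)(F)F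
F12 | step 10 | 3-[(1R,2R)-4-diazo-2-hydroxy-2-methyl-3-oxo-1-(trimethylsilyloxy)butyl]-6-SC-4H-pyran-4-one | C[C@@](O)([C@H](O[Si](C)(C)C)C1=COC(/C=C/C(C)=C/[C@@H](C)CCO[Si](CC)(CC)CC)=CC1=O)C(=O)C=[N+]=[N-]
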